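**Plan**

1. Atom labels used throughout: C1 = quaternary C–CH3, C2 and C3 = ring CH2, C4 = C(OH)iPr, C5 = ring-fusion CH, C6 = CH–O(ester), C7=C8(CH3), C9 = C=O, C10 = CH2. Bare numbers are compounds.
2. Enabling feature: C5–C10, with oxygen on C6 and C9 (para) and methyl on C8, are a 2,5-dimethoxy-4-methylphenyl ring. Only C1 is missing from the seven-membered ring; it sits between C5 and C10, three tether atoms (C2–C4) from C5.
3. Retrosynthesis: cut the ester C6–O; take C6–OH and C2–H2 back to ketone and xanthate level and the 7-ene-6,9-dione back to two methyl enol ethers; cut C1–C5 and C1–C10 (Büchner) to an aryl α-methyl α-diazo ketone; then cut C1=N2, C1–C2 (ethyl Grignard), C4–iPr (lithiation–borylation) and C3–C4 (allylboration) back to 2,5-dimethoxy-4-methylbenzaldehyde.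
4. Forward: the chain is built on the arene (C3, then isopropyl on C4, then C2–C1 and the diazo group). The five- and seven-membered rings form together in step 9. C2 is then deoxygenated and C6/C9 unmasked and adjusted.
5. Stereochemistry: C4 from catalytic asymmetric allylboration followed by a stereospecific 1,2-metallate rearrangement; C1 relayed from C4 in the Büchner step with a matched chiral ligand; C5 by equilibration to the trans ring fusion; C6 by C4–OH-directed hydride delivery.

Key step: step 9

Remark: the carbinol centres made in steps 6 and 10 and the methine between the carbonyls of 13 are erased later; they are carried as epimer mixtures and left undefined in the SMILES.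
Remark: aldehyde 1 is a catalogue compound (also available by formylation of 2,5-dimethoxytoluene).

**Step 1**
Reactants: 1 2,5-dimethoxy-4-methylbenzaldehyde; 2 allylboronic acid pinacol ester
Product: 3 (S)-1-(2,5-dimethoxy-4-methylphenyl)but-3-en-1-ol
Conditions: 2 (1.2 equiv), (S)-TRIP phosphoric acid (5 mol%; the antipode that delivers the S alcohol), toluene, −30 °C; aqueous work-up
Reagents that add atoms: allylboronic acid pinacol ester (2), C=CCB1OC(C)(C)C(C)(C)O1
Why: Chiral phosphoric acid-catalysed allylboration of an aryl aldehyde, in which the catalyst organises the closed six-membered transition state and selects the aldehyde face, so the carbinol centre should form as S.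

**Step 2**
Reactants: 3 (S)-1-(2,5-dimethoxy-4-methylphenyl)but-3-en-1-ol
Product: 4 (S)-1-(2,5-dimethoxy-4-methylphenyl)but-3-en-1-yl N,N-diisopropylcarbamate
Conditions: iPr2NCOCl, Et3N, toluene, reflux
Reagents that add atoms: N,N-diisopropylcarbamoyl chloride, CC(C)N(C(C)C)C(Cl)=O
Why: O-Carbamoylation of a secondary alcohol installs the directing and leaving group for the next step without touching the stereocentre.

**Step 3**
Reactants: 4 (S)-1-(2,5-dimethoxy-4-methylphenyl)but-3-en-1-yl N,N-diisopropylcarbamate; 5 isopropylboronic acid pinacol ester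
Product: 7 (R)-3-(2,5-dimethoxy-4-methylphenyl)-2-methylhex-5-en-3-ol, via tertiary boronic ester 6 (not isolated)
Conditions: s-BuLi, Et2O, −78 °C; 5, −78 °C; MgBr2/MeOH, −78 °C → rt; then NaOH, H2O2, THF, 0 °C → rt
Reagents that add atoms: isopropylboronic acid pinacol ester (5), CC(C)B1OC(C)(C)C(C)(C)O1; hydrogen peroxide, OO
Why: Lithiation–borylation–oxidation, in which carbamate-directed benzylic lithiation and borylation proceed with retention, the isopropyl group migrates from boron to carbon with inversion as the carbamate leaves (1,2-metallate rearrangement) and C–B oxidation is stereoretentive, so isopropyl takes the place of hydrogen with the C–O geometry kept and C4 should be set as R.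

**Step 4**
Reactants: 7 (R)-3-(2,5-dimethoxy-4-methylphenyl)-2-methylhex-5-en-3-ol
Product: 8 (R)-triethyl{[3-(2,5-dimethoxy-4-methylphenyl)-2-methylhex-5-en-3-yl]oxy}silane
Conditions: TESOTf, 2,6-lutidine, CH2Cl2, −78 → 0 °C
Reagents that add atoms: triethylsilyl trifluoromethanesulfonate, CC[Si](CC)(CC)OS(=O)(=O)C(F)(F)F
Why: Silylation of a hindered tertiary alcohol with a silyl triflate and a hindered base; triethylsilyl is the smallest silyl group expected to survive steps 5–11, and it blocks O–H insertion in step 9.

**Step 5**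
Reactants: 8 (R)-triethyl{[3-(2,5-dimethoxy-4-methylphenyl)-2-methylhex-5-en-3-yl]oxy}silane
Product: 9 (R)-3-(2,5-dimethoxy-4-methylphenyl)-4-methyl-3-(triethylsilyloxy)pentanal
Conditions: OsO4 (cat.), NaIO4, 2,6-lutidine, dioxane/H2O, rt
Reagents that add atoms: sodium periodate (terminal oxidant, oxygen delivered through OsO4), [Na+].[O-]I(=O)(=O)=O
Why: Lemieux–Johnson cleavage of the terminal alkene under buffered conditions, which avoids ozone on the electron-rich arene and leaves the silyl ether intact.

**Step 6**
Reactants: 9 (R)-3-(2,5-dimethoxy-4-methylphenyl)-4-methyl-3-(triethylsilyloxy)pentanal; 10 ethylmagnesium bromide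
Product: 11 (5R)-5-(2,5-dimethoxy-4-methylphenyl)-6-methyl-5-(triethylsilyloxy)heptan-3-ol (C3 epimers)
Conditions: EtMgBr, THF, −78 → 0 °C; NH4Cl work-up
Reagents that add atoms: ethylmagnesium bromide (10), CC[Mg]Br
Why: Grignard addition to an aldehyde brings in C1 and its methyl group; the new carbinol centre is oxidised away in step 7, so its configuration does not matter.

**Step 7**
Reactants: 11 (5R)-5-(2,5-dimethoxy-4-methylphenyl)-6-methyl-5-(triethylsilyloxy)heptan-3-ol
Product: 12 (R)-5-(2,5-dimethoxy-4-methylphenyl)-6-methyl-5-(triethylsilyloxy)heptan-3-one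
Conditions: Dess–Martin periodinane, NaHCO3, CH2Cl2, rt
Reagents that add atoms: none
Why: Dess–Martin oxidation of a secondary alcohol to the ethyl ketone under buffered, non-epimerising conditions.

**Step 8**
Reactants: 12 (R)-5-(2,5-dimethoxy-4-methylphenyl)-6-methyl-5-(triethylsilyloxy)heptan-3-one
Product: 14 (R)-2-diazo-5-(2,5-dimethoxy-4-methylphenyl)-6-methyl-5-(triethylsilyloxy)heptan-3-one, via trifluoroacetyl ketone 13 (not isolated)
Conditions: LiHMDS, THF, −78 °C; CF3CO2CH2CF3; then 4-acetamidobenzenesulfonyl azide, Et3N, H2O (1 equiv), MeCN, rt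
Reagents that add atoms: 2,2,2-trifluoroethyl trifluoroacetate (trifluoroacetyl group of 13), O=C(OCC(F)(F)F)C(F)(F)F; 4-acetamidobenzenesulfonyl azide (two nitrogen atoms of 14), CC(=O)Nc1ccc(cc1)S(=O)(=O)N=[N+]=[N-]
Why: Detrifluoroacetylative diazo transfer, in which kinetic enolisation should occur at the ethyl CH2 (the other α-carbon is neopentyl), Claisen-type trifluoroacetylation activates that carbon, and the sulfonyl azide transfers N2 with loss of the trifluoroacetyl group.

**Step 9**
Reactants: 14 (R)-2-diazo-5-(2,5-dimethoxy-4-methylphenyl)-6-methyl-5-(triethylsilyloxy)heptan-3-one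
Product: 16 bicyclic trienone (C5=C6(OMe), C7=C8(Me), C9(OMe)=C10; C1(Me) R, C2 ketone, C4(OTES)(iPr) R; angular methyl syn to the C4 oxygen), via norcaradiene 15 (not isolated)
Conditions: [Cu(MeCN)4]PF6 (5 mol%), (S,S)-tBu-box or its antipode (whichever is matched with C4), NaBARF, CH2Cl2, 40 °C, slow addition of 14
Reagents that add atoms: none
Why: Dinitrogen loss gives a copper carbene whose carbon C1 adds across the ipso–ortho bond C5–C10 (forming C1–C5 and C1–C10) to give norcaradiene 15, which opens by 6π disrotatory electrocyclisation to cycloheptatriene 16; this is the intramolecular Büchner reaction, known for aryl-tethered α-methyl α-diazo ketones, which give 8a-methylazulenones. The five-membered ring (C1–C5) closes in the cyclopropanation, the carbene reaching the ipso carbon through the three-atom tether C2–C3–C4, and the seven-membered ring arises when the C5–C10 bond of the norcaradiene breaks, so that the benzene ring is expanded by C1. C1 is controlled by C4: in the rotamer that lets the tether reach C5–C10, one of the two remaining C4 substituents lies next to the methoxy-bearing C6 and the carbene methyl; the compact silyloxy group should take that place and the isopropyl group turn to the C10 side, so the angular methyl ends syn to the C4 oxygen and anti to isopropyl (larger benzylic group anti to the angular methyl is the sense known for this reaction class), and the matched bis(oxazoline) ligand reinforces it. Addition to C5–C10 and not C5–C6 is secured by the methoxy group on C6, which makes that bond fully substituted. Cyclopropanation has to beat rearomatising C–H substitution at C10, insertion into the isopropyl C–H bond, attack on the ether oxygen and 1,2-hydride shift from the methyl group; copper(I) in place of electrophilic rhodium(II) carboxylates and the hindered, weakly basic silyl ether oxygen serve this. C1 has no hydrogen, so 16 cannot isomerise by 1,5-hydrogen shift.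

**Step 10**
Reactants: 16 bicyclic trienone
Product: 17 C2 alcohol of 16 (C2 epimers)
Conditions: NaBH4, MeOH/THF, 0 °C
Reagents that add atoms: none
Why: Borohydride reduction of the cyclopentanone removes the carbonyl that could assist acid-triggered cyclopropane cleavage and rearomatisation in step 12; the new carbinol centre is erased in step 14.

**Step 11**
Reactants: 17 C2 alcohol
Product: 18 C2 O-(S-methyl dithiocarbonate) of 17
Conditions: NaH, CS2, THF, 0 °C; then MeI
Reagents that add atoms: carbon disulfide, S=C=S; iodomethane, CI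
Why: Xanthate formation (alkoxide addition to CS2, then S-methylation) masks the C2 hydroxyl through steps 12–13 and prepares the radical deoxygenation; enol ethers and silyl ether are stable to base.

**Step 12**
Reactants: 18 xanthate
Product: 19 β-hydroxy ene-dione xanthate (C6 and C9 ketones, C7=C8(Me), free C4–OH, C5–H anti to the angular methyl)
Conditions: 1 M aq. HCl, THF, 0 °C until both enol ethers are hydrolysed, then rt until the silyl ether is cleaved; neutral work-up, used at once
Reagents that add atoms: water, O
Why: Acid hydrolysis of the two methyl enol ethers (C-protonation at C5 and C10, hemiketal collapse) should precede cleavage of the tertiary silyl ether, and C5, now α to the C6 ketone, can equilibrate through the enol to the trans-fused isomer in which C6 avoids the isopropyl group and accepts a hydrogen bond from C4–OH.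

**Step 13**
Reactants: 19 β-hydroxy ene-dione xanthate
Product: 20 4,6-diol xanthate (C6–OH on the face of C5–H, C9 enone intact)
Conditions: Me4NBH(OAc)3, MeCN/AcOH, −30 → −20 °C
Reagents that add atoms: none
Why: Hydroxyl-directed (Evans–Saksena) reduction, in which the borohydride bound to the C4 oxygen delivers hydride to the C6 carbonyl face that is syn to C4, setting C6 with its oxygen anti to C4 across C5, while the unassisted C9 ketone is not reduced by this reagent.

**Step 14**
Reactants: 20 4,6-diol xanthate
Product: 21 lancerodiol (1R,4R,5S,6S)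
Conditions: Bu3SnH, AIBN (cat.), toluene, 80 °C
Reagents that add atoms: none
Why: Barton–McCombie deoxygenation; it is placed here because C1 no longer carries vinyl groups, so the C2 radical has no homoallyl/cyclopropylcarbinyl rearrangement path and is simply reduced.

**Step 15**
Reactants: 21 lancerodiol; 22 4-methoxybenzoyl chloride
Product: 23 lancerodiol p-methoxybenzoate (1R,4R,5S,6S)
Conditions: 22, DMAP, Et3N, CH2Cl2, 0 °C → rt
Reagents that add atoms: 4-methoxybenzoyl chloride (22), COc1ccc(cc1)C(Cl)=O
Why: DMAP-catalysed acylation of the secondary allylic C6 alcohol; the tertiary C4 alcohol should not react under these conditions.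

**Compound list**

1 | 2,5-dimethoxy-4-methylbenzaldehyde | COc1cc(C)c(OC)cc1C=O | starting material
2 | allylboronic acid pinacol ester | C=CCB1OC(C)(C)C(C)(C)O1 | starting material
3 | (S)-1-(2,5-dimethoxy-4-methylphenyl)but-3-en-1-ol | COc1cc(C)c(OC)cc1[C@@H](O)CC=C | intermediate
4 | (S)-1-(2,5-dimethoxy-4-methylphenyl)but-3-en-1-yl N,N-diisopropylcarbamate | COc1cc(C)c(OC)cc1[C@@H](OC(=O)N(C(C)C)C(C)C)CC=C | intermediate
5 | isopropylboronic acid pinacol ester | CC(C)B1OC(C)(C)C(C)(C)O1 | starting material
6 | (S)-2-[3-(2,5-dimethoxy-4-methylphenyl)-2-methylhex-5-en-3-yl]-4,4,5,5-tetramethyl-1,3,2-dioxaborolane | COc1cc(C)c(OC)cc1[C@](B2OC(C)(C)C(C)(C)O2)(C(C)C)CC=C | intermediate (not isolated)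
7 | (R)-3-(2,5-dimethoxy-4-methylphenyl)-2-methylhex-5-en-3-ol | COc1cc(C)c(OC)cc1[C@](O)(C(C)C)CC=C | intermediate
8 | (R)-triethyl{[3-(2,5-dimethoxy-4-methylphenyl)-2-methylhex-5-en-3-yl]oxy}silane | COc1cc(C)c(OC)cc1[C@](O[Si](CC)(CC)CC)(C(C)C)CC=C | intermediate
9 | (R)-3-(2,5-dimethoxy-4-methylphenyl)-4-methyl-3-(triethylsilyloxy)pentanal | COc1cc(C)c(OC)cc1[C@](O[Si](CC)(CC)CC)(C(C)C)CC=O | intermediate
10 | ethylmagnesium bromide | CC[Mg]Br | starting material
11 | (5R)-5-(2,5-dimethoxy-4-methylphenyl)-6-methyl-5-(triethylsilyloxy)heptan-3-ol, C3 epimers | COc1cc(C)c(OC)cc1[C@](O[Si](CC)(CC)CC)(C(C)C)CC(O)CC | intermediate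
12 | (R)-5-(2,5-dimethoxy-4-methylphenyl)-6-methyl-5-(triethylsilyloxy)heptan-3-one | COc1cc(C)c(OC)cc1[C@](O[Si](CC)(CC)CC)(C(C)C)CC(=O)CC | intermediate
13 | (6R)-6-(2,5-dimethoxy-4-methylphenyl)-1,1,1-trifluoro-3,7-dimethyl-6-(triethylsilyloxy)octane-2,4-dione | COc1cc(C)c(OC)cc1[C@](O[Si](CC)(CC)CC)(C(C)C)CC(=O)C(C)C(=O)C(F)(F)F | intermediate (not isolated)
14 | (R)-2-diazo-5-(2,5-dimethoxy-4-methylphenyl)-6-methyl-5-(triethylsilyloxy)heptan-3-one | COc1cc(C)c(OC)cc1[C@](O[Si](CC)(CC)CC)(C(C)C)CC(=O)C(C)=[N+]=[N-] | intermediate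
15 | norcaradiene: cyclopropane C1–C5–C10, diene C6(OMe)=C7, C8(Me)=C9(OMe), C2 ketone, C4(OTES)(iPr) | C[C@]12C(=O)C[C@@](O[Si](CC)(CC)CC)(C(C)C)[C@]13C(OC)=CC(C)=C(OC)[C@H]23 | intermediate (not isolated)
16 | (3R,8aR)-4,7-dimethoxy-6,8a-dimethyl-3-(propan-2-yl)-3-(triethylsilyloxy)-3,8a-dihydroazulen-1(2H)-one | C12=C(OC)C=C(C)C(OC)=C[C@@]1(C)C(=O)C[C@@]2(O[Si](CC)(CC)CC)C(C)C | intermediate
17 | C2 alcohol of 16 (azulen-1-ol, C2 epimers) | C12=C(OC)C=C(C)C(OC)=C[C@@]1(C)C(O)C[C@@]2(O[Si](CC)(CC)CC)C(C)C | intermediate
18 | O-(C2) S-methyl dithiocarbonate of 17 | C12=C(OC)C=C(C)C(OC)=C[C@@]1(C)C(OC(=S)SC)C[C@@]2(O[Si](CC)(CC)CC)C(C)C | intermediate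
19 | trans-fused 4-hydroxy-4-isopropyl-1,8-dimethyl hydroazulen-7-ene-6,9-dione carrying the C2 xanthate | O=C1C=C(C)C(=O)C[C@@]2(C)C(OC(=S)SC)C[C@@](O)(C(C)C)[C@H]12 | intermediate
20 | C2 xanthate of lancerodiol (4,6-diol, 7-en-9-one) | O[C@H]1C=C(C)C(=O)C[C@@]2(C)C(OC(=S)SC)C[C@@](O)(C(C)C)[C@H]12 | intermediate
21 | lancerodiol | O[C@H]1C=C(C)C(=O)C[C@@]2(C)CC[C@@](O)(C(C)C)[C@H]12 | intermediate
22 | 4-methoxybenzoyl chloride | COc1ccc(cc1)C(Cl)=O | starting material
23 | lancerodiol p-methoxybenzoate | COc1ccc(C(=O)O[C@H]2C=C(C)C(=O)C[C@@]3(C)CC[C@@](O)(C(C)C)[C@H]23)cc1 | target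

**Totals**

Total step count: 15. Longest linear sequence: 15 steps (from 1).

**The three steps most likely to fail**

Step 9. The carbene may add to the arene face opposite to the one wanted, so that the angular methyl ends anti to the C4 oxygen, or it may be diverted into rearomatising C–H substitution at C10. The fallback sets out from 12 and returns at 19. It ties the C4 oxygen to the C6 oxygen so that the facial outcome is fixed by a ring and not by a size difference.
- Ceric ammonium nitrate in aqueous acetonitrile should demethylate 12 oxidatively and remove the silyl group, giving hydroxy quinone F1.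
- Dithionite reduces it to hydroquinone triol F2.
- Diisopropylsilyl bis(triflate)/2,6-lutidine closes the six-membered silylene across the C6 phenol and the C4 carbinol, and TIPSOTf caps the C9 phenol, giving silylene ketone F3.
- Diazo transfer as in step 8, through trifluoroacetyl ketone F4 (not isolated), gives diazo ketone F5.
- In the copper-catalysed Büchner reaction of F5, through norcaradiene F6 (not isolated), the ring-bound oxygen is held on the C6 side, so the angular methyl can only end syn to it; the product is bis(silyl enol ether) F7.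
- Borohydride reduction gives alcohol F8 and NaH/CS2/MeI gives xanthate F9.
- Aqueous HF in acetonitrile cleaves both silyl enol ethers and the silyl ether and leads to 19.

Step 12. The tertiary C4 oxygen may be lost, either by ionisation of the allylic C4–O bond before the C5=C6 enol ether is hydrolysed or by acid-promoted β-elimination once C6 is a ketone; C5 may also settle as the cis-fused epimer. The fallback sets out from 18 and returns at 19. It separates the events so that the tertiary oxygen is never free while acid is present.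
- Oxalic acid on wet silica in THF hydrolyses only the two enol ethers and gives the silyl-protected ene-dione F10.
- F10 cannot undergo retro-aldol cleavage and can be equilibrated at C5 under neutral to weakly basic conditions.
- HF·pyridine buffered with pyridine (THF, 0 °C) then frees the tertiary alcohol and gives 19.

Step 3. The lithiated carbamate may lose configurational integrity, or the hindered isopropyl boronate may add and migrate sluggishly, so that 7 forms in low enantiomeric purity or not at all. The fallback sets out from 1 and returns at 7. It creates the tertiary centre by enantioface-selective allylation of a ketone instead of a stereospecific rearrangement.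
- Isopropylmagnesium chloride adds to 1 to give racemic alcohol F11.
- Dess–Martin oxidation gives aryl isopropyl ketone F12.
- Catalytic asymmetric allylboration of F12 with 2 (chiral biphenol catalyst) gives 7.

**Further compounds**

F1 | step 9 | 2-[(3R)-3-hydroxy-2-methyl-5-oxoheptan-3-yl]-5-methyl-1,4-benzoquinone | O=C1C=C(C)C(=O)C=C1[C@](O)(C(C)C)CC(=O)CC
F2 | step 9 | (R)-5-(2,5-dihydroxy-4-methylphenyl)-5-hydroxy-6-methylheptan-3-one | Oc1cc(C)c(O)cc1[C@](O)(C(C)C)CC(=O)CC
F3 | step 9 | (R)-1-[2,2,4-triisopropyl-7-methyl-6-(triisopropylsilyloxy)-4H-1,3,2-benzodioxasilin-4-yl]butan-2-one | CC(C)[Si](C(C)C)(C(C)C)Oc1cc2c(cc1C)O[Si](C(C)C)(C(C)C)O[C@@]2(C(C)C)CC(=O)CC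
F4 | step 9 | trifluoroacetyl ketone of F3 (1,1,1-trifluoro-3-methyl-2,4-dione side chain) | CC(C)[Si](C(C)C)(C(C)C)Oc1cc2c(cc1C)O[Si](C(C)C)(C(C)C)O[C@@]2(C(C)C)CC(=O)C(C)C(=O)C(F)(F)F
F5 | step 9 | α-methyl α-diazo ketone of F3 | CC(C)[Si](C(C)C)(C(C)C)Oc1cc2c(cc1C)O[Si](C(C)C)(C(C)C)O[C@@]2(C(C)C)CC(=O)C(C)=[N+]=[N-]
F6 | step 9 | silylene-bridged norcaradiene | C[C@]12C(=O)C[C@@](O[Si](C(C)C)(C(C)C)O4)(C(C)C)[C@]13C4=CC(C)=C(O[Si](C(C)C)(C(C)C)C(C)C)[C@H]23
F7 | step 9 | silylene-bridged bicyclic trienone (C6–O–Si–O–C4 ring, C9–OTIPS) | C12=C3C=C(C)C(O[Si](C(C)C)(C(C)C)C(C)C)=C[C@@]1(C)C(=O)C[C@]2(C(C)C)O[Si](C(C)C)(C(C)C)O3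
F8 | step 9 | C2 alcohol of F7 (C2 epimers) | C12=C3C=C(C)C(O[Si](C(C)C)(C(C)C)C(C)C)=C[C@@]1(C)C(O)C[C@]2(C(C)C)O[Si](C(C)C)(C(C)C)O3
F9 | step 9 | C2 xanthate of F8 | C12=C3C=C(C)C(O[Si](C(C)C)(C(C)C)C(C)C)=C[C@@]1(C)C(OC(=S)SC)C[C@]2(C(C)C)O[Si](C(C)C)(C(C)C)O3
F10 | step 12 | C4 triethylsilyl ether of 19 | O=C1C=C(C)C(=O)C[C@@]2(C)C(OC(=S)SC)C[C@@](O[Si](CC)(CC)CC)(C(C)C)[C@H]12
F11 | step 3 | rac-1-(2,5-dimethoxy-4-methylphenyl)-2-methylpropan-1-ol | COc1cc(C)c(OC)cc1C(O)C(C)C
F12 | step 3 | 1-(2,5-dimethoxy-4-methylphenyl)-2-methylpropan-1-one | COc1cc(C)c(OC)cc1C(=O)C(C)C
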